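Petrosin A is taken apart at the two C1–Ce bonds. C1 of each quinolizidin-2-one (ring A) is α to the C2 ketone and carries the last methylene, Ce, of the five-carbon chain that starts at C9 of the other unit. Each bond can therefore arise from an allyl β-keto ester at C1 with loss of CO2. In one operation, palladium excises both ester tethers of a 20-membered head-to-tail diolide, forms both C1–Ce bonds and contracts the ring to the 16-membered carbocycle. The precursor is the heterochiral bis(allyl β-keto ester) diolide, assembled by thermal acylketene cyclodimerisation of a racemic hydroxy tert-butyl β-keto ester monomer.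

Key step: step 8

Remark: atoms are numbered as in quinolizidine (ring A: C1–C4, N5, C10; ring B: N5, C6–C10; C10 is C9a in systematic names; Ca–Ce is the chain from C9; primes mark the second unit). The target is meso, its two halves being mirror images, so the monomer is made racemic and drawn as one enantiomer, and the heterochiral dimer is the one carried on.

Step 1
Reactants: 1 tert-butyl 2-oxopiperidine-1-carboxylate; 2 4-iodobut-1-ene
Product: 3 tert-butyl 3-(but-3-en-1-yl)-2-oxopiperidine-1-carboxylate (racemic)
Conditions: LiN(SiMe3)2, THF, −78 °C; then 2, DMPU, −78 → −20 °C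
Reagents that add atoms: none
Why: Enolate alkylation, in which the Boc group acidifies C3 and blocks nitrogen so that the lithium enolate should be alkylated by the primary iodide in an SN2 reaction; the new stereocentre (the later C9) is formed racemic on purpose, because the meso target needs both enantiomers in equal amounts.

Step 2
Reactants: 3 tert-butyl 3-(but-3-en-1-yl)-2-oxopiperidine-1-carboxylate; 4 (Z)-but-2-ene-1,4-diol
Product: 5 tert-butyl 3-[(E)-5-hydroxypent-3-en-1-yl]-2-oxopiperidine-1-carboxylate (racemic)
Conditions: 4 (3 equiv), second-generation Grubbs catalyst RuCl2(=CHPh)(H2IMes)(PCy3) (3 mol %), CH2Cl2, 40 °C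
Reagents that add atoms: none
Why: Olefin cross-metathesis of a terminal alkene with a symmetrical allylic diol should give mainly the (E)-allylic alcohol under thermodynamic control, and it is run at the carbamate stage so that no basic nitrogen can bind the ruthenium carbene; a small (Z) share is harmless because the alkene geometry is erased in step 9.

Step 3
Reactants: 5 tert-butyl 3-[(E)-5-hydroxypent-3-en-1-yl]-2-oxopiperidine-1-carboxylate
Product: 6 tert-butyl 2-hydroxy-3-[(E)-5-hydroxypent-3-en-1-yl]piperidine-1-carboxylate (diastereomer mixture)
Conditions: LiBHEt3 (2.2 equiv), THF, −78 °C; then H2O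
Reagents that add atoms: none
Why: Partial hydride reduction of an N-acyl lactam, in which the Boc-activated carbonyl takes up one hydride and the tetrahedral lithium alkoxide survives at −78 °C, so the reaction should stop at the hemiaminal (one further equivalent of hydride is spent on the hydroxyl group); the new hemiaminal centre is of no consequence.

Step 4
Reactants: 7 tert-butyl acetate; 8 methacrolein
Product: 9 tert-butyl 3-hydroxy-4-methylpent-4-enoate (racemic)
Conditions: LiN(iPr)2, THF, −78 °C; then 8; AcOH quench at −78 °C
Reagents that add atoms: none
Why: Aldol addition, in which the lithium ester enolate adds 1,2 to the enal at low temperature; the new carbinol centre is racemic and is removed in step 5.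

Step 5
Reactants: 9 tert-butyl 3-hydroxy-4-methylpent-4-enoate
Product: 10 tert-butyl 4-methyl-3-oxopent-4-enoate
Conditions: Dess–Martin periodinane, CH2Cl2, 0 °C → rt; used at once
Reagents that add atoms: none
Why: Dess–Martin oxidation of a secondary allylic alcohol under nearly neutral conditions should give the Nazarov-type keto ester without polymerising the isopropenyl ketone.

Step 6
Reactants: 6 tert-butyl 2-hydroxy-3-[(E)-5-hydroxypent-3-en-1-yl]piperidine-1-carboxylate; 10 tert-butyl 4-methyl-3-oxopent-4-enoate
Product: 12 tert-butyl rel-(1R,3R,9S,9aS)-9-[(E)-5-hydroxypent-3-en-1-yl]-3-methyl-2-oxooctahydro-2H-quinolizine-1-carboxylate (racemic monomer), via cyclic imine 11 (not isolated)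
Conditions: CF3CO2H/CH2Cl2 (1:4), 0 °C → rt; concentrate; then 10 (1.3 equiv), Et3N, MeOH, 0 °C → rt
Reagents that add atoms: none
Why: Acid removes the Boc group and dehydrates the hemiaminal to imine 11, which should undergo the known formal aza-[4+2] annulation of cyclic imines with Nazarov reagents (Mannich addition of the β-keto ester carbon C1 to C10 and aza-Michael addition of nitrogen to the enone terminus C4) to close ring A; the C1–C10 bond forms anti to the C9 chain and the Mannich step is reversible, so the trans-fused quinolizidine with H-9 trans to H-10 and an equatorial C3 methyl group (set by enolisation) is expected, while C1 stays labile.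

Step 7
Reactants: 12 racemic monomer (two molecules, one of each enantiomer)
Product: 15 heterochiral 20-membered bis(allyl β-keto ester) diolide, via acylketene 13 (not isolated), via open-chain hydroxy ester dimer 14 (not isolated)
Conditions: PhMe (0.01 M), reflux (110 °C), 4 Å molecular sieves in a Soxhlet thimble (removal of t-BuOH), Ar
Reagents that add atoms: none
Why: Thermal acylketene formation and trapping, in which the enolised tert-butyl β-keto ester loses tert-butanol to the α-oxoketene 13 that only an alcohol can capture, so head-to-tail pairing to 14 and then closure of the unstrained 20-membered ring are enforced (the 10-membered lactone of a single monomer is a disfavoured medium ring); no stereocentre is created, and the heterochiral pairing needed for the meso target should form beside the homochiral diolide, from which it is separated by chromatography.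

Step 8
Reactants: 15 heterochiral 20-membered bis(allyl β-keto ester) diolide
Product: 17 tetradehydropetrosin A (16-membered carbocycle with two (E) chain alkenes), via 18-membered keto lactone 16 (not isolated)
Conditions: Pd(PPh3)4 (10 mol %), THF (0.005 M), 25 → 60 °C, Ar
Reagents that add atoms: none
Why: Proposed new method: zerovalent palladium should add oxidatively to each allylic C–O bond of 15; the β-keto carboxylate set free loses CO2 to a C1 enolate (or is C-allylated at C1 first and then decarboxylates, which makes the same bond), and the enolate carbon attacks the CH2 terminus Ce of its π-allyl partner, which gives the C1–Ce bond and an (E)-alkene and returns the catalyst. The closest known reaction type is the Tsuji–Saegusa decarboxylative allylation of allyl β-keto esters (the palladium version of the Carroll rearrangement), and the new element is its twofold use as a ring contraction of a macrodiolide. The 16-membered carbocycle closes in two successive ring contractions, 20 to 18 (compound 16) and 18 to 16, each by recombination of an enolate with its own π-allyl partner, to which it stays tied by the rest of the ring and by ion pairing, so dilution only has to suppress crossover between molecules. C1 and C1′ are the new stereocentres; axial attack on the enolate would already place the chain axial as in the target, but these centres are α to a ketone, so their kinetic configuration is not relied on and is settled in step 9 under the control of the equatorial C9 chain across the ring fusion. The step needs attack at the primary rather than the internal allyl carbon, C- rather than N-allylation, and C1 rather than C3 as the nucleophilic carbon: the PPh3-bound π-allyl palladium unit is attacked at its less hindered end, N-allyl ammonium salts of the tertiary amines re-ionise under the catalyst and drain back, and the enolate is born at C1 because that is where the carboxylate sat.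

Step 9
Reactants: 17 tetradehydropetrosin A (as formed, epimeric at C1 and C1′)
Product: 18 petrosin A
Conditions: H2 (1 atm), 10% Pd/C, K2CO3, MeOH, rt
Reagents that add atoms: none
Why: Heterogeneous hydrogenation saturates both disubstituted chain alkenes and leaves ketones and amines alone, while carbonate in methanol equilibrates C1, C1′, C3 and C3′ through the enolates to the most stable arrangement, in which the C3 methyl group is equatorial and the C1 chain is axial (H-1 cis to H-10) because an equatorial C1 chain would clash with the equatorial C9 chain across the ring fusion, and this is the configuration of petrosin A.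

Compound list

1 | tert-butyl 2-oxopiperidine-1-carboxylate (N-Boc-2-piperidone) | O=C1CCCCN1C(=O)OC(C)(C)C | starting material
2 | 4-iodobut-1-ene | C=CCCI | starting material
3 | tert-butyl 3-(but-3-en-1-yl)-2-oxopiperidine-1-carboxylate (racemic) | C=CCCC1CCCN(C(=O)OC(C)(C)C)C1=O | intermediate
4 | (Z)-but-2-ene-1,4-diol | OC/C=C\CO | starting material
5 | tert-butyl 3-[(E)-5-hydroxypent-3-en-1-yl]-2-oxopiperidine-1-carboxylate (racemic) | OC/C=C/CCC1CCCN(C(=O)OC(C)(C)C)C1=O | intermediate
6 | tert-butyl 2-hydroxy-3-[(E)-5-hydroxypent-3-en-1-yl]piperidine-1-carboxylate (diastereomer mixture; both centres are erased or reset in step 6) | OC/C=C/CCC1CCCN(C(=O)OC(C)(C)C)C1O | intermediate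
7 | tert-butyl acetate | CC(=O)OC(C)(C)C | starting material
8 | methacrolein (2-methylprop-2-enal) | CC(=C)C=O | starting material
9 | tert-butyl 3-hydroxy-4-methylpent-4-enoate (racemic) | CC(=C)C(O)CC(=O)OC(C)(C)C | intermediate
10 | tert-butyl 4-methyl-3-oxopent-4-enoate | CC(=C)C(=O)CC(=O)OC(C)(C)C | intermediate
11 | (E)-5-(3,4,5,6-tetrahydropyridin-3-yl)pent-2-en-1-ol (cyclic imine; racemic, ring C3 labile) | OC/C=C/CCC1CCCN=C1 | intermediate
12 | tert-butyl rel-(1R,3R,9S,9aS)-9-[(E)-5-hydroxypent-3-en-1-yl]-3-methyl-2-oxooctahydro-2H-quinolizine-1-carboxylate (racemic; trans-fused; H-9 trans to H-9a; C1 labile, partly enolised) | C[C@@H]1CN2CCC[C@H](CC/C=C/CO)[C@H]2[C@@H](C(=O)OC(C)(C)C)C1=O | intermediate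
13 | rel-(3R,9S,9aS)-9-[(E)-5-hydroxypent-3-en-1-yl]-3-methyl-1-(oxomethylidene)hexahydro-2H-quinolizin-2-one (acylketene from 12) | C[C@@H]1CN2CCC[C@H](CC/C=C/CO)[C@H]2C(=C=O)C1=O | intermediate
14 | open-chain heterochiral dimer: the C1 carboxyl of a (1R,3R,9S,9aS) unit that keeps its free hydroxyl esterifies the (E)-pentenyl alcohol of a (1S,3S,9R,9aR) unit that keeps its tert-butyl ester | C[C@@H]1CN2CCC[C@H](CC/C=C/CO)[C@H]2[C@@H](C(=O)OC/C=C/CC[C@@H]3CCCN4C[C@H](C)C(=O)[C@@H](C(=O)OC(C)(C)C)[C@@H]34)C1=O | intermediate
15 | heterochiral 20-membered diolide: each C1 carboxyl esterifies the (E)-5-hydroxypent-3-enyl chain on C9 of the other quinolizidin-2-one; halves (1R,3R,9S,9aS) and (1S,3S,9R,9aR); C1 and C1′ labile | C[C@@H]1CN2CCC[C@@H]3CC/C=C/COC(=O)[C@@H]4C(=O)[C@@H](C)CN5CCC[C@@H](CC/C=C/COC(=O)[C@@H](C1=O)[C@H]32)[C@H]45 | intermediate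
16 | 18-membered keto lactone: one C9–CH2CH2CH=CH–CH2–C1′ chain formed, one allyl β-keto ester tether left | C[C@@H]1CN2CCC[C@@H]3CC/C=C/C[C@@H]4C(=O)[C@@H](C)CN5CCC[C@@H](CC/C=C/COC(=O)[C@@H](C1=O)[C@H]32)[C@H]45 | intermediate
17 | tetradehydropetrosin A: 16-membered carbocycle, both C9–Ca–Cb–Cc=Cd–Ce–C1′ chains with (E) alkenes; the epimer with the target configuration at C1 and C1′ is drawn | C[C@@H]1CN2CCC[C@@H]3CC/C=C/C[C@@H]4C(=O)[C@@H](C)CN5CCC[C@@H](CC/C=C/C[C@@H](C1=O)[C@H]32)[C@H]45 | intermediate
18 | petrosin A (meso; halves (1R,3R,9S,9aS) and (1S,3S,9R,9aR)) | C[C@@H]1CN2CCC[C@@H]3CCCCC[C@@H]4C(=O)[C@@H](C)CN5CCC[C@@H](CCCCC[C@@H](C1=O)[C@H]32)[C@H]45 | target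

Total step count: 9. Longest linear sequence: 7 steps (steps 1, 2, 3, 6, 7, 8, 9); steps 4 and 5 make the annulation partner.

Steps most likely to fail

Step 8. After ionisation the β-keto carboxylate may lose CO2 and simply be protonated, the π-allyl unit may eliminate to a diene, or enolate and allyl partners of different molecules may combine to oligomers. The fallback uses known chemistry, does without the ester tether and sets out from 12. The alcohol is converted into the allylic methyl carbonate F1 (ClCO2Me, pyridine, CH2Cl2, 0 °C). Slow addition of F1 to Pd(PPh3)4 in THF at high dilution should give the 16-membered bis(tert-butyl β-keto ester) F2 with quaternary C1 and C1′. It would form by two Tsuji–Trost allylic alkylations of the β-keto ester carbon C1, first between two molecules head to tail and then ring-closing, with the methoxide released from the carbonate as the base. CF3CO2H in CH2Cl2 followed by warming removes both tert-butyl esters with decarboxylation and gives 17, where the route is rejoined before step 9. The heterochiral isomer is separated from the homochiral one at the stage of F2 or 17.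

Step 7. Chain growth to linear oligomers and larger rings may outrun ring closure at the dimer stage, and long heating may erode the β-amino ketone (retro-Mannich opening, decarboxylation by traces of water). The fallback is a stepwise assembly that sets out from 12. Part of 12 is silylated to the tert-butyldimethylsilyl ether F3 (TBSCl, imidazole, DMF). Heating 12 with an excess of F3 in concentrated toluene solution at 110 °C should acylate the only free hydroxyl group present, mainly by the acylketene from F3, and give the silylated open-chain dimer F4. The surplus of F3 is recovered, and the heterochiral open-chain dimer is separated from the homochiral one here. HF·pyridine in THF removes the silyl group and gives 14, now isolated. Heating 14 alone at high dilution in toluene closes the second ester bond and returns to the route at 15.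

Step 6. The isopropenyl ketone 10 may polymerise, imine 11 may self-condense through its enamine tautomer, and facial selectivity at C10 relative to C9 may be poor. In the fallback ring A is built by two separate bond formations and a Dieckmann condensation; it sets out from 6. Imine 11, released as in step 6, should undergo a decarboxylative Mannich reaction with mono-tert-butyl malonate (3-tert-butoxy-3-oxopropanoic acid, CH2Cl2, rt) anti to the C9 chain to give the trans-2,3-disubstituted piperidine β-amino ester F5. Aza-Michael addition of the secondary amine to methyl methacrylate (MeOH, 60 °C) gives the amino diester F6. Dieckmann condensation (KOtBu, 2.2 equiv, THF, 0 °C), in which the enolate of the tert-butyl acetate arm attacks the methyl ester, closes ring A and returns to the route at 12.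

Further compounds

F1 | step 8 | tert-butyl rel-(1R,3R,9S,9aS)-9-[(E)-5-(methoxycarbonyloxy)pent-3-en-1-yl]-3-methyl-2-oxooctahydro-2H-quinolizine-1-carboxylate (racemic) | C[C@@H]1CN2CCC[C@H](CC/C=C/COC(=O)OC)[C@H]2[C@@H](C(=O)OC(C)(C)C)C1=O
F2 | step 8 | heterochiral 16-membered carbocycle with both (E) chain alkenes and a tert-butoxycarbonyl group on each quaternary C1 and C1′ (configuration at C1 and C1′ open) | C[C@@H]1CN2CCC[C@@H]3CC/C=C/CC4(C(=O)OC(C)(C)C)C(=O)[C@@H](C)CN5CCC[C@@H](CC/C=C/CC(C(=O)OC(C)(C)C)(C1=O)[C@H]32)[C@H]45
F3 | step 7 | tert-butyl rel-(1R,3R,9S,9aS)-9-[(E)-5-(tert-butyldimethylsilyloxy)pent-3-en-1-yl]-3-methyl-2-oxooctahydro-2H-quinolizine-1-carboxylate (racemic) | C[C@@H]1CN2CCC[C@H](CC/C=C/CO[Si](C)(C)C(C)(C)C)[C@H]2[C@@H](C(=O)OC(C)(C)C)C1=O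
F4 | step 7 | tert-butyldimethylsilyl ether of the open-chain heterochiral dimer 14 | C[C@@H]1CN2CCC[C@H](CC/C=C/CO[Si](C)(C)C(C)(C)C)[C@H]2[C@@H](C(=O)OC/C=C/CC[C@@H]3CCCN4C[C@H](C)C(=O)[C@@H](C(=O)OC(C)(C)C)[C@@H]34)C1=O
F5 | step 6 | tert-butyl 2-[rel-(2R,3S)-3-[(E)-5-hydroxypent-3-en-1-yl]piperidin-2-yl]acetate (racemic, 2,3-trans) | N1CCC[C@H](CC/C=C/CO)[C@H]1CC(=O)OC(C)(C)C
F6 | step 6 | methyl 3-[rel-(2R,3S)-2-(2-tert-butoxy-2-oxoethyl)-3-[(E)-5-hydroxypent-3-en-1-yl]piperidin-1-yl]-2-methylpropanoate (epimer mixture at the methyl-bearing carbon) | COC(=O)C(C)CN1CCC[C@H](CC/C=C/CO)[C@H]1CC(=O)OC(C)(C)C
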